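The route rests on a one-flask (4+2) annulation that builds the cyclohexene ring (C5–C10, eudesmane numbering) from a C5–C6 unit and a C7–C10 unit. Silyl enol ether 6, made from (S)-citronellal so that its C3 stereocentre becomes C4, condenses with the methyl ketone of butenolide 13 (Mukaiyama aldol, loss of water) to give the tetrasubstituted C5=C10 enal; indium then converts the bromomethyl group into an allylindium that adds through C7 to C6. The step exploits the C6 carbinol lying next to the C7–C11(=C13) methylene lactone unit, and the C9 tether enforces the cis ring fusion. The precursors are an acyclic enol silane and a 3-(bromomethyl)butenolide.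

Key step: step 10

Remark on numbering: C1–C4 and C15 are the side chain, C5–C10 the ring, C14 the methyl on C10, C11–C13 and O8 the lactone.

Remark (assumption): the facial sense of the BINOL–Ti(OiPr)4 catalyst in step 6 is assigned by analogy with other unsaturated aldehydes; if the (S)-alcohol formed instead, (S)-BINOL would be used.

**Fragment A (C1–C6, C15)**

Step 1
Reactants: 1 (S)-citronellal
Product: 2 (S)-8,8-dimethoxy-2,6-dimethyloct-2-ene
Conditions: HC(OMe)3, MeOH, PPTS (cat.), 0 → 25 °C
Reagents that add atoms: trimethyl orthoformate, COC(OC)OC
Why: Acid-catalysed acetalization with the orthoformate as water scavenger masks the aldehyde before ozonolysis; the mild pyridinium acid should avoid the carbonyl-ene cyclization of citronellal and does not touch the stereocentre.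

Step 2
Reactants: 2 (S)-8,8-dimethoxy-2,6-dimethyloct-2-ene
Product: 3 (S)-6,6-dimethoxy-4-methylhexan-1-ol
Conditions: O3, CH2Cl2/MeOH, −78 °C; then NaBH4, −78 → 0 °C
Reagents that add atoms: ozone, [O-][O+]=O
Why: Ozonolysis with reductive borohydride work-up cleaves the only alkene to the primary alcohol (the future C1–OH), the acetal being inert.

Step 3
Reactants: 3 (S)-6,6-dimethoxy-4-methylhexan-1-ol
Product: 4 (S)-6,6-dimethoxy-4-methylhexyl acetate
Conditions: Ac2O, Et3N, DMAP (cat.), CH2Cl2, 0 °C
Reagents that add atoms: acetic anhydride, CC(=O)OC(C)=O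
Why: DMAP-catalysed acetylation installs the C1 acetate of the target early, an ester that should survive all later steps.

Step 4
Reactants: 4 (S)-6,6-dimethoxy-4-methylhexyl acetate
Product: 5 (S)-4-methyl-6-oxohexyl acetate
Conditions: AcOH/H2O/THF (3:1:1), 40 °C
Reagents that add atoms: water, O
Why: Acetal hydrolysis in aqueous acetic acid releases the C6 aldehyde without cleaving the primary acetate.

Step 5
Reactants: 5 (S)-4-methyl-6-oxohexyl acetate
Product: 6 (S)-6-[(tert-butyldimethylsilyl)oxy]-4-methylhex-5-enyl acetate (mainly Z enol ether)
Conditions: TBSOTf, Et3N, CH2Cl2, 0 °C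
Reagents that add atoms: tert-butyldimethylsilyl trifluoromethanesulfonate, CC(C)(C)[Si](C)(C)OS(=O)(=O)C(F)(F)F
Why: Soft enolization (silyl triflate plus amine) gives the silyl enol ether that serves as the C5 nucleophile; its geometry is irrelevant because C5 becomes sp2, and the β-stereocentre is not enolizable.

**Fragment B (C7–C14)**

Step 6
Reactants: 7 acrolein; 8 tributyl(2-methylallyl)stannane
Product: 9 (R)-2-methylhexa-1,5-dien-4-ol
Conditions: (R)-BINOL (10 mol %), Ti(OiPr)4 (10 mol %), 4 Å molecular sieves, CH2Cl2, −20 °C; aq. NaHCO3
Reagents that add atoms: none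
Why: Keck asymmetric allylation, in which the BINOL–titanium Lewis acid directs the methallylstannane to one face of the aldehyde and so sets the carbinol centre that becomes C8.

Step 7
Reactants: 9 (R)-2-methylhexa-1,5-dien-4-ol; 10 2-(bromomethyl)acrylic acid
Product: 11 (R)-2-methylhexa-1,5-dien-4-yl 2-(bromomethyl)acrylate
Conditions: DCC, DMAP (cat.), CH2Cl2, 0 °C
Reagents that add atoms: none
Why: Steglich esterification joins C12 to O8 with retention at the carbinol carbon, since only the O–H bond reacts.

Step 8
Reactants: 11 (R)-2-methylhexa-1,5-dien-4-yl 2-(bromomethyl)acrylate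
Product: 12 (R)-3-(bromomethyl)-5-(2-methylallyl)furan-2(5H)-one
Conditions: second-generation Hoveyda–Grubbs catalyst (5 mol %), toluene, 80 °C
Reagents that add atoms: none
Why: Ring-closing metathesis: the catalyst loads on the monosubstituted vinyl group and closes the five-membered butenolide (C7=C11) onto the acrylate, while the methallyl group could only give a four-membered ring and stays intact.

Step 9
Reactants: 12 (R)-3-(bromomethyl)-5-(2-methylallyl)furan-2(5H)-one
Product: 13 (R)-3-(bromomethyl)-5-(2-oxopropyl)furan-2(5H)-one
Conditions: O3 (1 equiv, Sudan Red 7B end point), pyridine, CH2Cl2, −78 °C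
Reagents that add atoms: ozone, [O-][O+]=O
Why: Chemoselective ozonolysis: the electron-rich 1,1-disubstituted alkene reacts far faster than the electron-poor butenolide double bond, and pyridine decomposes the carbonyl oxide so that no nucleophilic reductant meets the allylic bromide.

**Annulation and endgame**

Step 10
Reactants: 6 (S)-6-[(tert-butyldimethylsilyl)oxy]-4-methylhex-5-enyl acetate; 13 (R)-3-(bromomethyl)-5-(2-oxopropyl)furan-2(5H)-one
Product: 16 6-epi-1-O-acetylbritannilactone (6S alcohol; cis-fused lactone; hydroxyl trans to the C7–C11 bond), via hydroxy aldehyde 14 (not isolated), via enal 15 (not isolated)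
Conditions: TiCl4 (1.1 equiv), CH2Cl2, −78 → 0 °C; then THF, aq. NaHCO3 to pH 7, sat. aq. NH4Cl, indium powder, 25 °C
Reagents that add atoms: none
Why: TiCl4 activates the ketone of 13 for Mukaiyama aldol addition of enol silane 6 (C5 to C10), and the tertiary titanium aldolate 14 should lose water on warming (E1cB through the aldehyde enol) to give the tetrasubstituted enal 15. After buffering, indium inserts into the allylic C13–Br bond and the allylindium adds through its γ-carbon C7 to the aldehyde carbon C6 (Barbier reaction, SE2′), moving the butenolide double bond to the exocyclic C11=C13 position; the closest known reaction types are the Mukaiyama aldol condensation of ketones and the indium- or zinc-mediated intramolecular Barbier cyclization of 3-(bromomethyl)butenolides onto aldehydes. The carbocycle closes in a 6-exo-trig manner at the carbonyl carbon through a chair Zimmerman–Traxler array (In, C13, C11, C7, C6, O). C7 is set by the substrate, because the C9 tether can deliver the aldehyde only to the butenolide face on which it sits, so H7 and H8 end up cis with C8 unchanged; C6 is set by the closed transition state with the s-trans enal and C5 equatorial, which should place the hydroxyl trans to the C7–C11 bond (6S). The step needs the enal isomer with CHO cis to C9, 1,2- rather than 1,4-addition, and γ- rather than α-attack of the allyl metal; the first is favoured because the bulky C4 branch avoids the butenolide arm and the isomers can equilibrate under TiCl4, the others because 1,4-addition or attack through C13 would need a four- or eight-membered ring. Any 6R epimer is no loss, since step 11 erases C6.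

Step 11
Reactants: 16 6-epi-1-O-acetylbritannilactone
Product: 17 6-oxo compound (cyclohexenone with the ketone at C6 conjugated to C5=C10; cis-fused α-methylene lactone)
Conditions: Dess–Martin periodinane, NaHCO3, CH2Cl2, 0 °C
Reagents that add atoms: none
Why: Dess–Martin oxidation of the allylic alcohol under buffered, non-basic conditions gives the enone and removes the C6 centre without deprotonating C7.

Step 12
Reactants: 17 6-oxo compound
Product: 18 1-O-acetylbritannilactone (6R alcohol; hydroxyl cis to the C7–C11 bond and to O8)
Conditions: CeCl3·7H2O, NaBH4, MeOH, −78 °C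
Reagents that add atoms: none
Why: Luche reduction delivers hydride 1,2 to the enone from the convex face of the cis-fused bicycle, anti to the C7–C11 bond, which should give the all-cis 6R alcohol and spare the α-methylene lactone at this temperature.

Step 13
Reactants: 18 1-O-acetylbritannilactone
Product: 19 1,6-O,O-diacetylbritannilactone
Conditions: Ac2O, pyridine, DMAP (cat.), CH2Cl2, 0 °C
Reagents that add atoms: acetic anhydride, CC(=O)OC(C)=O
Why: DMAP-catalysed acetylation of the one remaining secondary alcohol gives the diacetate with retention at C6.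

**Compound list**

1 | (S)-citronellal | O=CC[C@@H](C)CCC=C(C)C | starting material
2 | (S)-8,8-dimethoxy-2,6-dimethyloct-2-ene | COC(OC)C[C@@H](C)CCC=C(C)C | intermediate
3 | (S)-6,6-dimethoxy-4-methylhexan-1-ol | COC(OC)C[C@@H](C)CCCO | intermediate
4 | (S)-6,6-dimethoxy-4-methylhexyl acetate | COC(OC)C[C@@H](C)CCCOC(C)=O | intermediate
5 | (S)-4-methyl-6-oxohexyl acetate | O=CC[C@@H](C)CCCOC(C)=O | intermediate
6 | (S,Z)-6-[(tert-butyldimethylsilyl)oxy]-4-methylhex-5-enyl acetate | CC(=O)OCCC[C@H](C)/C=C\O[Si](C)(C)C(C)(C)C | intermediate
7 | acrolein | C=CC=O | starting material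
8 | tributyl(2-methylallyl)stannane | CC(=C)C[Sn](CCCC)(CCCC)CCCC | starting material
9 | (R)-2-methylhexa-1,5-dien-4-ol | C=C[C@H](O)CC(C)=C | intermediate
10 | 2-(bromomethyl)acrylic acid | OC(=O)C(=C)CBr | starting material
11 | (R)-2-methylhexa-1,5-dien-4-yl 2-(bromomethyl)acrylate | C=C(CBr)C(=O)O[C@@H](C=C)CC(C)=C | intermediate
12 | (R)-3-(bromomethyl)-5-(2-methylallyl)furan-2(5H)-one | BrCC1=C[C@@H](CC(C)=C)OC1=O | intermediate
13 | (R)-3-(bromomethyl)-5-(2-oxopropyl)furan-2(5H)-one | BrCC1=C[C@@H](CC(C)=O)OC1=O | intermediate
14 | β-hydroxy aldehyde from the aldol addition (mixture at C5 and C10; 4S, 8R) | O=CC([C@@H](C)CCCOC(C)=O)C(C)(O)C[C@H]1OC(=O)C(CBr)=C1 | intermediate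
15 | (Z)-enal with CHO cis to C9 (4S, 8R) | O=C/C([C@@H](C)CCCOC(C)=O)=C(/C)C[C@H]1OC(=O)C(CBr)=C1 | intermediate
16 | 6-epi-1-O-acetylbritannilactone (6S alcohol) | C=C1C(=O)O[C@@H]2CC(C)=C([C@@H](C)CCCOC(C)=O)[C@@H](O)[C@H]12 | intermediate
17 | 6-oxo compound (enone) | C=C1C(=O)O[C@@H]2CC(C)=C([C@@H](C)CCCOC(C)=O)C(=O)[C@H]12 | intermediate
18 | 1-O-acetylbritannilactone (6R alcohol) | C=C1C(=O)O[C@@H]2CC(C)=C([C@@H](C)CCCOC(C)=O)[C@H](O)[C@H]12 | intermediate
19 | 1,6-O,O-diacetylbritannilactone (4S,6R,7R,8R) | C=C1C(=O)O[C@@H]2CC(C)=C([C@@H](C)CCCOC(C)=O)[C@H](OC(C)=O)[C@H]12 | target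

Total step count: 13. Longest linear sequence: 9 steps (steps 1–5 and 10–13).

**Steps most likely to fail**

Step 10. The aldol addition of the β-branched enol silane to the methyl ketone may be slow or revert on warming (retro-aldol), dehydration may stay incomplete, the unwanted enal isomer may not equilibrate, and the allylindium may be protonated before it closes the ring. The fallback makes the C5–C10 bond by an acetal/enol ether condensation instead. It sets out from 4 and 13. Acetal 4 is converted with TMSOTf and iPr2NEt into methyl enol ether F1, and ketone 13 with HC(OMe)3, MeOH and PPTS into dimethyl ketal F2. BF3·OEt2 (cat.) in CH2Cl2 at −40 °C couples the two to methoxy acetal F3. In the same flask aqueous HCl in THF hydrolyses the acetal and eliminates methanol to give enal 15, and buffering followed by indium powder closes the ring. The fallback comes back to the route at 16.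

Step 11. Enolization of the 6-oxo compound toward C7 may move the exocyclic double bond into conjugation or expel the lactone oxygen from C8, which would lead on to aromatization. The fallback avoids the ketone altogether: Mitsunobu inversion of 16 with acetic acid (PPh3, DIAD, AcOH, toluene, 0 → 25 °C) should give the 6R acetate directly. It sets out from 16 and comes back at 19, skipping 17 and 18 and making no new compound.

Step 8. Ring closure onto the hindered, electron-poor 1,1-disubstituted acrylate may be slow, so that oligomerization by cross-metathesis or loss of catalyst through the allylic bromide takes over. The fallback sets out from 9. The alcohol is esterified (DCC, DMAP) with 2-{[(tert-butyldimethylsilyl)oxy]methyl}acrylic acid to ester F4, ring-closing metathesis gives silyloxymethyl butenolide F5, and PPh3·Br2 in CH2Cl2 converts the silyl ether directly into the bromide. The fallback comes back to the route at 12.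

Further compounds
F1 | step 10 | (S)-6-methoxy-4-methylhex-5-enyl acetate (E/Z mixture) | CC(=O)OCCC[C@H](C)C=COC
F2 | step 10 | (R)-3-(bromomethyl)-5-(2,2-dimethoxypropyl)furan-2(5H)-one | BrCC1=C[C@@H](CC(C)(OC)OC)OC1=O
F3 | step 10 | β-methoxy dimethyl acetal from the coupling (mixture at C5 and C10; 4S, 8R) | COC(OC)C([C@@H](C)CCCOC(C)=O)C(C)(OC)C[C@H]1OC(=O)C(CBr)=C1
F4 | step 8 | (R)-2-methylhexa-1,5-dien-4-yl 2-{[(tert-butyldimethylsilyl)oxy]methyl}acrylate | C=C(CO[Si](C)(C)C(C)(C)C)C(=O)O[C@@H](C=C)CC(C)=C
F5 | step 8 | (R)-3-{[(tert-butyldimethylsilyl)oxy]methyl}-5-(2-methylallyl)furan-2(5H)-one | CC(C)(C)[Si](C)(C)OCC1=C[C@@H](CC(C)=C)OC1=O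
F0 | step 11 | none | none
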